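**Remarks before the route**

- Numbering: labdane numbering is used for C1–C13 and for the methyls C17 (on C8), C19 (β on C4) and C20 (on C10). C18 is the α-substituent on C4. C14 and C15 continue the chain and C16 is the methyl on C13. The butenolide carbons are C21 (ring CH–O), C22 (C–CH3), C23 (=CH), C24 (C=O) and C25 (methyl on C22).
- Assumption: larixol (1) is taken as a purchasable natural isolate, and (S)-but-3-ene-1,2-diol (19) and (triphenylphosphoranylidene)ketene (30) as catalogue reagents.

## Analysis of the target

Compound 33 is a C25 terpenoid: a trans-fused labdane-type decalin (ring A: C1–C5, C10; ring B: C5–C10) whose C9 carries a nine-carbon chain ending in a 4-methylfuran-2(5H)-one. The decalin holds six stereocentres: C4 (CH2OH = C18, α and equatorial; CH3 = C19, axial), C5 (α-H), C6 (α-OH, equatorial), C8 (α-OH equatorial, β-CH3 axial), C9 (α-H) and C10 (β-CH3). The chain adds an E-trisubstituted C13=C14 alkene and two adjacent carbinol centres, C15 (S) and C21 (S), which are syn in the extended chain. The sensitive parts are the butenolide (conjugate acceptor, C21–H vinylogously acidic, opened by base), the C15 allylic alcohol (ionises towards the tertiary C13 terminus under acid) and the tertiary 8α-hydroxyl (closes onto any carbonyl at C13). The natural diol 1 already supplies the decalin skeleton with C5, C6, C9 and C10 correctly configured; it lacks the C8 carbinol, an oxygen on one of two geminal, unactivated methyls at C4, and the butenolide arm. The real difficulty is therefore telling C18 from C19, followed by a convergent chain synthesis that controls C13=C14, C15 and C21. The strategy rests on one geometric feature: C4 and C6 are both bonded to C5 and the equatorial C4–C18 and C6–O bonds are parallel, so the 6α-oxygen of ring B and C18 of ring A are in syn-pentane contact while axial C19 points to the β-face; a silicon atom on O6 can bridge to C18 in a strain-free six-membered ring and to no other methyl.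

## Retrosynthetic reasoning

33 ⇒ 32. The last operation only removes silicon from O6, O8, O15 and O18. The butenolide does not tolerate strong base and the C15 allylic carbinol does not tolerate strong acid, so all four hydroxyls are carried as triethylsilyl ethers that fall off together under buffered, mildly acidic desilylation.

32 ⇒ 29 + 30. The lactone is cut at O21–C24 and at C22=C23. This keeps the most fragile ring out of all earlier steps and reduces it to the α-hydroxy methyl ketone 29 plus the two-carbon ketene ylide 30. Forward, O21 must be acylated and an intramolecular Wittig reaction on the C22 ketone must close the ring without disturbing C21. Cutting at C21–O instead would create C21 late and without control.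

29 ⇒ 28 ⇒ 27. O21 is masked as a p-methoxybenzyl ether, which is also the chelating group needed one step earlier. The C22 ketone is traced back to a terminal vinyl group (C22=C25) by a Wacker-type oxidation. A vinyl group is inert to organometallics and silylation, and it avoids having to differentiate two secondary hydroxyls at C21 and C22.

27 ⇒ 26 ⇒ 18 + 23. The C14–C15 bond is cut between the alkenyl carbon and the carbinol. This is the convergent cut: it separates the terpenoid iodide 18 from the four-carbon aldehyde 23, whose single stereocentre (C21) comes from the chiral pool. The C21 alkoxy group then sets C15 by chelation; 33 needs the 15,21-syn arrangement, which is the chelation product. The alkene geometry is fixed in 18 before the union. Aldehyde 23 goes back through 22 and 21 to diol 19 and acetal 20.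

18 ⇒ 16 ⇒ 14. The E-alkene is disconnected at the C13–C16 methyl bond and the C14–metal bond. Syn-carbometalation of the terminal alkyne 16 puts the new methyl cis to the metal and gives only the E isomer, whereas olefination of ketone 14 would give E/Z mixtures. Alkyne 16 comes from methyl ketone 14 by formal dehydration through an enol derivative.

14 ⇒ 13 ⇒ 12. These are protecting-group changes. The ketone is released only after O8 is silylated, because a free 8α-hydroxyl would close onto C13.

12 ⇒ 11. The C18–O bond is traced to a C18–Si bond; oxidation with retention of the carbon framework releases the 6α,18-diol and removes the tether.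

11 ⇒ 10 (key disconnection). The Si–C18 bond of the oxasilinane is cut back to a C18–H bond and an Si–H bond on a tether held by O6. No skeletal bond is made, but C4 becomes a stereocentre. The cut is placed here because the C6 oxygen is needed in 33 anyway and is the only handle within reach of C18.

10 ⇒ 8 + 9, and 8 ⇒ 6. The tether is put on O6 with silane 9 once O8 is blocked; the selectively 8-O-silylated 8 comes from diol 6 through its bis-silyl ether 7.

6 ⇒ 5 ⇒ 4 ⇒ 2 + 3 ⇒ 1. The 8α-carbinol comes from the exocyclic C8=C17 alkene by α-face epoxidation and hydride opening at C17. The ketal 4 is made from ketone 2 and glycol 3 before C8 is hydroxylated, to avoid cyclisation of O8 onto C13. Ketone 2 is the product of oxidative excision of C14 and C15 from 1.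

## Alternatives that were turned down

Alternative 1: Disconnection at C4–C5 and C9–C10, i.e. both rings, back to an open-chain C15 epoxy diene whose trisubstituted epoxide carries one methyl and one silyloxymethyl group.
- Forward key step: a Lewis acid opens the epoxide at the future C4; the C5=C10 and then the C8=C9 alkene attack in a chair–chair array, and proton loss leaves the C7=C8 alkene of A1 (3β-hydroxy-18-(tert-butyldiphenylsilyloxy)drim-7-en-11-yl acetate).
- For it: one step makes two rings and sets C4, C5, C9 and C10 relative to each other. Which C4 substituent becomes C18 is written into the epoxide geometry, so no C–H functionalisation is needed. On that point, and on independence from a natural isolate, it is stronger than the chosen route.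
- Against it for 33: A1 has an oxygen at C3 that must be removed, no oxygen at C6, and no tertiary alcohol at C8 (the C7=C8 alkene must be hydrated with the right face selectivity while C6 is oxidised next to it). Its chain stops at C11, so C12, C13 and C16 must still be attached. The absolute configuration would rest on a site-selective asymmetric epoxidation of one of three trisubstituted alkenes, and cation–olefin bicyclisations often stop after one ring or give alkene isomers.
- Comparison: from A1 to the stage of 14 well over ten steps are expected, against ten from 1. The chosen route offers C5, C6, C9, C10 and the chain to C13 ready-made and uses the C6 oxygen as the director.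

Alternative 2: Disconnection of the C8–O bond of an 8α,12-lactone and, before that, of the whole aromatic ring C of dehydroabietic acid A2, whose carboxyl carbon is C18.
- Forward key step: strong protic acid protonates the tetrasubstituted C8=C9 alkene of the ring-C-excised unsaturated acid at C9 on the α-face; the C12 carboxyl captures the C8 cation and gives the trans-fused γ-lactone A3 (6α,18-diacetoxy 8α,12-lactone of sclareolide type).
- For it: C18 is oxidised from the start, so the C18/C19 question never arises; here it is clearly stronger than a C–H silylation. A2 is cheap, C4, C5 and C10 are correct, and the lactonisation sets C8 and C9 together.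
- Against it: excising an aromatic ring (C12–C14 with the isopropyl group) needs a long oxidative degradation, and the C6 oxygen must be brought in from the benzylic C7 position. In the acidic key step the 6α-acetate sits two carbons from the C8 cation, so elimination towards C7 and loss of acetate compete, and protonation of C9 from the wrong face gives the 9-epi series. A3 ends at C12 at the carboxyl level, so the chain must be rebuilt from one carbon further back than in 14.
- Comparison: clearly longer. The chosen route gives up the built-in C18 oxygen but takes C6–OH, C9 and the C11–C13 chain from 1 and needs one C–H functionalisation to make up for it.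

Alternative 3: Disconnection of the C7–C8 bond by a retro-1,2-shift that contracts ring B to a cyclopentene carrying a tertiary hydroxyl and an acetyl group on C9.
- Forward key step: base-mediated α-ketol rearrangement; the C9 alkoxide pushes allylic C7 onto the acetyl carbonyl carbon, which becomes C8 (hydroxyl and methyl), while C9 becomes a ketone. The product is A4 (8α-hydroxy-8β-methyl-9-oxo Δ5-octalin, 18-benzyl ether).
- For it: the tertiary C8 carbinol and ring B arise in one step driven by relief of ring strain. The route is de novo, so C18 is differentiated by construction (stronger than the chosen route on this point and on freedom to vary the skeleton), and the C9 ketone is a place to attach the chain.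
- Against it: the ring-contracted precursor needs an enantioselective synthesis with the quaternary centres C4 and C10 in the right relative configuration. Two groups on C9 (C7 and C10) can migrate, the rearrangement is reversible, and the C8 configuration is a thermodynamic outcome. The C9 ketone lies between two fully substituted carbons, so adding the chain and then removing the C9 oxygen with 9α-H is difficult, and C5=C6 must still become 5α-H/6α-OH.
- Comparison: the longest option. The chosen route obtains the same C8 carbinol in two steps from the exocyclic alkene of 1.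

Key step: step 7

## Route

Step 1
Reactants: 1 larixol, (13S)-labda-8(17),14-diene-6α,13-diol
Product: 2 6α-hydroxy-14,15-dinorlabd-8(17)-en-13-one
Conditions: KMnO4, BnEt3NCl, CH2Cl2, 0 °C to rt
Reagents that add atoms: none
Why: Permanganate degradation of a tertiary vinyl carbinol: dihydroxylation of the vinyl group, glycol cleavage and oxidative decarboxylation of the α-hydroxy acid excise C14 and C15 and turn the C13 carbinol into the methyl ketone; the less electron-rich 1,1-disubstituted C8=C17 alkene and the hindered 6α-hydroxyl should survive under cold phase-transfer conditions.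

Step 2
Reactants: 2 6α-hydroxy-14,15-dinorlabd-8(17)-en-13-one; 3 ethylene glycol
Product: 4 13,13-(ethylenedioxy)-14,15-dinorlabd-8(17)-en-6α-ol
Conditions: ethylene glycol, PPTS (cat.), benzene, reflux, Dean–Stark
Reagents that add atoms: ethylene glycol (3), OCCO
Why: Acid-catalysed ketalisation with azeotropic removal of water; the weak acid should not isomerise the exocyclic alkene, and the ketal is installed before C8 is hydroxylated because an 8α-hydroxy-13-ketone would cyclise under the same conditions.

Step 3
Reactants: 4 13,13-(ethylenedioxy)-14,15-dinorlabd-8(17)-en-6α-ol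
Product: 5 8α,17-epoxy-13,13-(ethylenedioxy)-14,15-dinorlabdan-6α-ol (epoxide oxygen α, C17 β)
Conditions: mCPBA, NaHCO3, CH2Cl2, 0 °C
Reagents that add atoms: 3-chloroperbenzoic acid (mCPBA), OOC(=O)c1cccc(Cl)c1
Why: Prilezhaev epoxidation; the peracid should approach C8=C17 from the equatorial α-face because the axial β trajectory at C8 is blocked 1,3-diaxially by the C20 methyl, and the homoallylic 6α-hydroxyl can hydrogen-bond the reagent on the same face, which places the C8 oxygen α.

Step 4
Reactants: 5 8α,17-epoxy-13,13-(ethylenedioxy)-14,15-dinorlabdan-6α-ol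
Product: 6 13,13-(ethylenedioxy)-14,15-dinorlabdane-6α,8α-diol (8β-methyl)
Conditions: LiAlH4, THF, 0 °C to reflux
Reagents that add atoms: none
Why: Reductive epoxide opening by SN2 attack of hydride on the unsubstituted carbon C17; the C8–O bond is not touched, so the α-oxygen becomes the equatorial 8α-hydroxyl and C17 the axial methyl, and the ketal is inert to hydride.

Step 5
Reactants: 6 13,13-(ethylenedioxy)-14,15-dinorlabdane-6α,8α-diol
Product: 8 13,13-(ethylenedioxy)-8α-(trimethylsilyloxy)-14,15-dinorlabdan-6α-ol, via 6α,8α-bis(trimethylsilyl) ether 7 (not isolated)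
Conditions: TMSOTf, Et3N, CH2Cl2, −78 to 0 °C; then K2CO3, MeOH, 0 °C
Reagents that add atoms: trimethylsilyl triflate (TMSOTf), C[Si](C)(C)OS(=O)(=O)C(F)(F)F
Why: Exhaustive silylation followed by chemoselective base-catalysed methanolysis; the secondary Si–O bond at C6 is solvolysed much faster than the tertiary one at C8, which frees O6 for the tether and leaves O8 blocked.

Step 6
Reactants: 8 13,13-(ethylenedioxy)-8α-(trimethylsilyloxy)-14,15-dinorlabdan-6α-ol; 9 diethylsilane
Product: 10 6α-(diethylsilyloxy)-13,13-(ethylenedioxy)-8α-(trimethylsilyloxy)-14,15-dinorlabdane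
Conditions: [Ir(cod)OMe]2 (cat.), Et2SiH2, THF, rt to 50 °C; volatiles removed, used crude
Reagents that add atoms: diethylsilane (9), CC[SiH2]CC
Why: Iridium-catalysed dehydrogenative coupling of an alcohol with a dihydrosilane (O–H plus Si–H to O–Si with loss of H2); with a hindered secondary alcohol it should stop at the monoalkoxy hydrosilane, and the ketal and the trimethylsilyl ether are inert.

Step 7
Reactants: 10 6α-(diethylsilyloxy)-13,13-(ethylenedioxy)-8α-(trimethylsilyloxy)-14,15-dinorlabdane
Product: 11 6α-O,18-C-(diethylsilanediyl)-bridged 13,13-(ethylenedioxy)-8α-(trimethylsilyloxy)-14,15-dinorlabdane (six-membered ring O6–SiEt2–C18–C4–C5–C6; C19 methyl β)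
Conditions: [Rh(cod)Cl]2 (2 mol %), Xantphos (4.5 mol %) [forms Rh(Xantphos)Cl], norbornene (2 equiv), THF, 100 °C, sealed tube
Reagents that add atoms: none
Why: Intramolecular dehydrogenative C–H silylation directed by a hydrosilyl ether, the known rhodium/Xantphos δ-silylation of alcohols that leads to 1,4-diols after oxidation. The chloride complex of monovalent rhodium adds the Si–H bond of 10, norbornene inserts into Rh–H and leaves as norbornane, and the resulting rhodium silyl cleaves a primary C–H bond of C18 by oxidative addition to trivalent rhodium; Si–C reductive elimination from the seven-membered rhodacycle then closes the ring. The ring formed is the six-membered 1-oxa-2-silacyclohexane O6–Si–C18–C4–C5–C6, closed at the Si–C18 bond as a chair that uses the existing gauche(+)/gauche(−) arrangement of O6 and C18 about C6–C5 and C5–C4. C4 becomes a stereocentre and its configuration is dictated by the substrate: the equatorial 6α-oxygen and the equatorial C18 methyl have parallel bonds on C6 and C4, whereas axial C19 could only be reached through a twist-boat ring. The step needs site selectivity among the δ-positions and no γ-closure; C4, C8 and C10 carry no hydrogen, C17 and C20 are axial on the β-face away from the equatorial oxygen, C3 is anti to C6, and the catalyst prefers primary over secondary C–H bonds. The ketal keeps the C13 carbonyl from being hydrosilylated and the trimethylsilyl ether keeps O8 from acquiring a second Si–H tether.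

Step 8
Reactants: 11 6α-O,18-C-(diethylsilanediyl)-bridged ketal
Product: 12 13,13-(ethylenedioxy)-14,15-dinorlabdane-6α,8α,18-triol
Conditions: 30% aq. H2O2, KHCO3, KF, THF/MeOH (1:1), 50 °C
Reagents that add atoms: hydrogen peroxide, OO
Why: Tamao–Fleming oxidation; fluoride raises the coordination number of the alkoxy-substituted silicon, hydroperoxide adds and C18 migrates from silicon to oxygen (a primary carbon, so no stereocentre is at stake and C4 is untouched), while the Si–O6 bond and the tertiary trimethylsilyl ether are methanolysed in the same basic fluoride medium.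

Step 9
Reactants: 12 13,13-(ethylenedioxy)-14,15-dinorlabdane-6α,8α,18-triol
Product: 13 13,13-(ethylenedioxy)-6α,8α,18-tris(triethylsilyloxy)-14,15-dinorlabdane
Conditions: TESOTf, 2,6-lutidine, CH2Cl2, −78 to 0 °C
Reagents that add atoms: triethylsilyl triflate (TESOTf), CC[Si](CC)(CC)OS(=O)(=O)C(F)(F)F
Why: Silyl ether formation with a silyl triflate, which should silylate the neopentyl primary, the hindered secondary and the tertiary hydroxyl alike; all three must be masked for the strongly basic and Lewis-acidic steps that follow, and triethylsilyl groups can be removed at the end under conditions the butenolide tolerates.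

Step 10
Reactants: 13 13,13-(ethylenedioxy)-6α,8α,18-tris(triethylsilyloxy)-14,15-dinorlabdane
Product: 14 6α,8α,18-tris(triethylsilyloxy)-14,15-dinorlabdan-13-one
Conditions: PPTS, acetone/H2O (10:1), 40 °C
Reagents that add atoms: water, O
Why: Acid-catalysed ketal hydrolysis (transketalisation to acetone); the dioxolane of an unhindered methyl ketone should cleave faster than the three hindered triethylsilyl ethers, and with O8 silylated the ketone cannot close to a hemiketal.

Step 11
Reactants: 14 6α,8α,18-tris(triethylsilyloxy)-14,15-dinorlabdan-13-one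
Product: 16 6α,8α,18-tris(triethylsilyloxy)-14,15-dinorlabd-13(16)-yne (terminal alkyne C12–C≡CH; its CH carbon becomes C14 of 33), via enol phosphate 15 (not isolated)
Conditions: LiN(i-Pr)2 (1.1 equiv), THF, −78 °C; ClP(O)(OEt)2; then LiN(i-Pr)2 (2.3 equiv), −78 °C to rt
Reagents that add atoms: none
Why: Methyl ketone to terminal alkyne through an enol phosphate; kinetic deprotonation takes the less hindered methyl, the enolate is trapped on oxygen, and a second base induces β-elimination of phosphate, the acetylide being protonated on work-up.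

Step 12
Reactants: 16 6α,8α,18-tris(triethylsilyloxy)-14,15-dinorlabd-13(16)-yne
Product: 18 (13E)-14-iodo-6α,8α,18-tris(triethylsilyloxy)-15-norlabd-13-ene, via alkenyldimethylalane 17 (not isolated)
Conditions: Me3Al (3 equiv), Cp2ZrCl2 (0.5 equiv), CH2Cl2, 0 °C to rt; then I2, THF, −30 °C
Reagents that add atoms: trimethylaluminium (Me3Al), C[Al](C)C; iodine (I2), [I][I]
Why: Zirconium-catalysed syn-methylalumination of a terminal alkyne followed by iodinolysis with retention; methyl goes to the internal carbon and aluminium to the terminal one on the same side, so only the E-alkene with the new C16 methyl cis to C14–I should form.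

Step 13
Reactants: 19 (S)-but-3-ene-1,2-diol; 20 4-methoxybenzaldehyde dimethyl acetal
Product: 21 (4S)-2-(4-methoxyphenyl)-4-vinyl-1,3-dioxolane (both epimers at the acetal carbon)
Conditions: PPTS (cat.), CH2Cl2, rt
Reagents that add atoms: 4-methoxybenzaldehyde dimethyl acetal (20), COC(OC)c1ccc(OC)cc1
Why: Acid-catalysed transacetalisation of a 1,2-diol; the stereocentre is not involved.

Step 14
Reactants: 21 (4S)-2-(4-methoxyphenyl)-4-vinyl-1,3-dioxolane
Product: 22 (S)-2-[(4-methoxybenzyl)oxy]but-3-en-1-ol
Conditions: i-Bu2AlH, CH2Cl2, −78 to 0 °C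
Reagents that add atoms: none
Why: Regioselective reductive opening of a p-methoxybenzylidene acetal; aluminium coordinates the less hindered primary oxygen, the acetal C–O bond breaks there, and hydride is delivered to the oxocarbenium ion, which should leave the p-methoxybenzyl group on the secondary oxygen.

Step 15
Reactants: 22 (S)-2-[(4-methoxybenzyl)oxy]but-3-en-1-ol
Product: 23 (S)-2-[(4-methoxybenzyl)oxy]but-3-enal
Conditions: Dess–Martin periodinane, NaHCO3, CH2Cl2, 0 °C; used at once
Reagents that add atoms: none
Why: Dess–Martin oxidation under buffered, base-free conditions, chosen so that the stereocentre, which is both α to the carbonyl and allylic, is neither enolised nor moved into conjugation.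

Step 16
Reactants: 18 (13E)-14-iodo-6α,8α,18-tris(triethylsilyloxy)-15-norlabd-13-ene; 23 (S)-2-[(4-methoxybenzyl)oxy]but-3-enal
Product: 26 (13E,15S,21S)-allylic alcohol with the C9 chain –CH2CH2–C(CH3)=CH–CH(OH)–CH(OPMB)–CH=CH2 on the 6α,8α,18-tris(triethylsilyloxy) decalin, via alkenyllithium 24 (not isolated), via alkenylmagnesium bromide 25 (not isolated)
Conditions: t-BuLi (2.1 equiv), Et2O, −78 °C; MgBr2·OEt2, −78 °C; then 23 (1.5 equiv), CH2Cl2, −78 °C
Reagents that add atoms: (S)-2-[(4-methoxybenzyl)oxy]but-3-enal (23), C=C[C@H](OCc1ccc(OC)cc1)C=O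
Why: Iodine–lithium exchange with retention of alkene geometry, transmetalation to magnesium and chelation-controlled 1,2-addition (Cram chelate); magnesium bridges the aldehyde oxygen and the p-methoxybenzyl ether oxygen, and the alkenyl group attacks from the side of the C21 hydrogen, opposite the vinyl group, which should give the 15,21-syn (15S) alcohol required in 33.

Step 17
Reactants: 26 (13E,15S,21S)-allylic alcohol
Product: 27 15-O-triethylsilyl ether of 26
Conditions: TESOTf, 2,6-lutidine, CH2Cl2, −78 °C
Reagents that add atoms: triethylsilyl triflate (TESOTf), CC[Si](CC)(CC)OS(=O)(=O)C(F)(F)F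
Why: Silyl ether formation; O15 must be blocked so that only O21 can be acylated in the annulation, and the same silyl group as on the ring allows one final deprotection.

Step 18
Reactants: 27 15-O-triethylsilyl ether of 26
Product: 28 (13E,15S,21R)-methyl ketone with the chain end –CH(OTES)–CH(OPMB)–C(=O)CH3 (spatial arrangement at C21 unchanged; the descriptor changes with the priorities)
Conditions: Pd(Quinox)Cl2 (5 mol %), AgSbF6 (12 mol %), 70% aq. t-BuOOH, CH2Cl2, 0 °C to rt
Reagents that add atoms: tert-butyl hydroperoxide, CC(C)(C)OO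
Why: Tsuji–Wacker oxidation with a quinoline–oxazoline complex of divalent palladium and hydroperoxide as oxidant, a catalyst system that gives methyl ketones from protected allylic alcohols; only the monosubstituted alkene should react, oxygen is delivered to the internal carbon C22, and the non-basic medium leaves C21 untouched.

Step 19
Reactants: 28 (13E,15S,21R)-methyl ketone
Product: 29 (13E,15S,21R)-α-hydroxy ketone with the chain end –CH(OTES)–CH(OH)–C(=O)CH3
Conditions: DDQ, CH2Cl2/pH 7 buffer, 0 °C
Reagents that add atoms: none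
Why: Oxidative cleavage of a p-methoxybenzyl ether (hydride abstraction by the quinone and hydrolysis of the oxocarbenium ion); the buffered medium should spare the silyl ethers and avoid enolisation of the ketone.

Step 20
Reactants: 29 (13E,15S,21R)-α-hydroxy ketone; 30 (triphenylphosphoranylidene)ketene
Product: 32 6,8,15,18-tetrakis-O-triethylsilyl ether of 33, via phosphoranylidene acetate 31 (not isolated)
Conditions: Ph3P=C=C=O (1.5 equiv), toluene, 90 °C
Reagents that add atoms: (triphenylphosphoranylidene)ketene (30), O=C=C=P(c1ccccc1)(c1ccccc1)c1ccccc1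
Why: Butenolide annulation with the Bestmann ylide; the O21–H bond adds across the ketene to give an ester-stabilised ylide, and an intramolecular Wittig reaction with the adjacent C22 ketone closes the five-membered unsaturated lactone under neutral conditions that should not epimerise C21.

Step 21
Reactants: 32 6,8,15,18-tetrakis-O-triethylsilyl ether of 33
Product: 33 target, (13E,15S,21S)-6α,8α,15,18-tetrahydroxy labdane-type butenolide
Conditions: HF·pyridine, pyridine, THF, 0 °C to rt
Reagents that add atoms: none
Why: Fluoride-mediated cleavage of the four Si–O bonds; the buffered, weakly acidic fluoride source should neither open or epimerise the butenolide nor ionise the C15 allylic alcohol.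

## Compound list

1 | larixol, (13S)-labda-8(17),14-diene-6α,13-diol | C=C[C@@](C)(O)CC[C@@H]1[C@@]2(C)CCCC(C)(C)[C@@H]2[C@@H](O)CC1=C | starting material
2 | 6α-hydroxy-14,15-dinorlabd-8(17)-en-13-one | CC(=O)CC[C@@H]1[C@@]2(C)CCCC(C)(C)[C@@H]2[C@@H](O)CC1=C | intermediate
3 | ethylene glycol | OCCO | starting material
4 | 13,13-(ethylenedioxy)-14,15-dinorlabd-8(17)-en-6α-ol | CC1(CC[C@@H]2[C@@]3(C)CCCC(C)(C)[C@@H]3[C@@H](O)CC2=C)OCCO1 | intermediate
5 | 8α,17-epoxy-13,13-(ethylenedioxy)-14,15-dinorlabdan-6α-ol | CC1(CC[C@@H]2[C@@]3(C)CCCC(C)(C)[C@@H]3[C@@H](O)C[C@@]2(C4)O4)OCCO1 | intermediate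
6 | 13,13-(ethylenedioxy)-14,15-dinorlabdane-6α,8α-diol | CC1(CC[C@@H]2[C@@]3(C)CCCC(C)(C)[C@@H]3[C@@H](O)C[C@@]2(C)O)OCCO1 | intermediate
7 | 13,13-(ethylenedioxy)-6α,8α-bis(trimethylsilyloxy)-14,15-dinorlabdane | CC1(CC[C@@H]2[C@@]3(C)CCCC(C)(C)[C@@H]3[C@@H](O[Si](C)(C)C)C[C@@]2(C)O[Si](C)(C)C)OCCO1 | intermediate
8 | 13,13-(ethylenedioxy)-8α-(trimethylsilyloxy)-14,15-dinorlabdan-6α-ol | CC1(CC[C@@H]2[C@@]3(C)CCCC(C)(C)[C@@H]3[C@@H](O)C[C@@]2(C)O[Si](C)(C)C)OCCO1 | intermediate
9 | diethylsilane | CC[SiH2]CC | starting material
10 | 6α-(diethylsilyloxy)-13,13-(ethylenedioxy)-8α-(trimethylsilyloxy)-14,15-dinorlabdane | CC1(CC[C@@H]2[C@@]3(C)CCCC(C)(C)[C@@H]3[C@@H](O[SiH](CC)CC)C[C@@]2(C)O[Si](C)(C)C)OCCO1 | intermediate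
11 | 6α-O,18-C-(diethylsilanediyl)-bridged 13,13-(ethylenedioxy)-8α-(trimethylsilyloxy)-14,15-dinorlabdane | CC1(CC[C@@H]2[C@@]3(C)CCC[C@@](C)(C[Si]4(CC)CC)[C@@H]3[C@@H](O4)C[C@@]2(C)O[Si](C)(C)C)OCCO1 | intermediate
12 | 13,13-(ethylenedioxy)-14,15-dinorlabdane-6α,8α,18-triol | CC1(CC[C@@H]2[C@@]3(C)CCC[C@@](C)(CO)[C@@H]3[C@@H](O)C[C@@]2(C)O)OCCO1 | intermediate
13 | 13,13-(ethylenedioxy)-6α,8α,18-tris(triethylsilyloxy)-14,15-dinorlabdane | CC1(CC[C@@H]2[C@@]3(C)CCC[C@@](C)(CO[Si](CC)(CC)CC)[C@@H]3[C@@H](O[Si](CC)(CC)CC)C[C@@]2(C)O[Si](CC)(CC)CC)OCCO1 | intermediate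
14 | 6α,8α,18-tris(triethylsilyloxy)-14,15-dinorlabdan-13-one | CC(=O)CC[C@@H]1[C@@]2(C)CCC[C@@](C)(CO[Si](CC)(CC)CC)[C@@H]2[C@@H](O[Si](CC)(CC)CC)C[C@@]1(C)O[Si](CC)(CC)CC | intermediate
15 | diethyl 6α,8α,18-tris(triethylsilyloxy)-14,15-dinorlabd-13(16)-en-13-yl phosphate | C=C(OP(=O)(OCC)OCC)CC[C@@H]1[C@@]2(C)CCC[C@@](C)(CO[Si](CC)(CC)CC)[C@@H]2[C@@H](O[Si](CC)(CC)CC)C[C@@]1(C)O[Si](CC)(CC)CC | intermediate
16 | 6α,8α,18-tris(triethylsilyloxy)-14,15-dinorlabd-13(16)-yne | C#CCC[C@@H]1[C@@]2(C)CCC[C@@](C)(CO[Si](CC)(CC)CC)[C@@H]2[C@@H](O[Si](CC)(CC)CC)C[C@@]1(C)O[Si](CC)(CC)CC | intermediate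
17 | (13E)-14-(dimethylalumanyl)-6α,8α,18-tris(triethylsilyloxy)-15-norlabd-13-ene | C[Al](C)/C=C(\C)CC[C@@H]1[C@@]2(C)CCC[C@@](C)(CO[Si](CC)(CC)CC)[C@@H]2[C@@H](O[Si](CC)(CC)CC)C[C@@]1(C)O[Si](CC)(CC)CC | intermediate
18 | (13E)-14-iodo-6α,8α,18-tris(triethylsilyloxy)-15-norlabd-13-ene | I/C=C(\C)CC[C@@H]1[C@@]2(C)CCC[C@@](C)(CO[Si](CC)(CC)CC)[C@@H]2[C@@H](O[Si](CC)(CC)CC)C[C@@]1(C)O[Si](CC)(CC)CC | intermediate
19 | (S)-but-3-ene-1,2-diol | C=C[C@H](O)CO | starting material
20 | 4-methoxybenzaldehyde dimethyl acetal | COC(OC)c1ccc(OC)cc1 | starting material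
21 | (4S)-2-(4-methoxyphenyl)-4-vinyl-1,3-dioxolane | C=C[C@H]1COC(c2ccc(OC)cc2)O1 | intermediate
22 | (S)-2-[(4-methoxybenzyl)oxy]but-3-en-1-ol | C=C[C@H](OCc1ccc(OC)cc1)CO | intermediate
23 | (S)-2-[(4-methoxybenzyl)oxy]but-3-enal | C=C[C@H](OCc1ccc(OC)cc1)C=O | intermediate
24 | (13E)-14-lithio-6α,8α,18-tris(triethylsilyloxy)-15-norlabd-13-ene | [Li]/C=C(\C)CC[C@@H]1[C@@]2(C)CCC[C@@](C)(CO[Si](CC)(CC)CC)[C@@H]2[C@@H](O[Si](CC)(CC)CC)C[C@@]1(C)O[Si](CC)(CC)CC | intermediate
25 | (13E)-14-(bromomagnesio)-6α,8α,18-tris(triethylsilyloxy)-15-norlabd-13-ene | Br[Mg]/C=C(\C)CC[C@@H]1[C@@]2(C)CCC[C@@](C)(CO[Si](CC)(CC)CC)[C@@H]2[C@@H](O[Si](CC)(CC)CC)C[C@@]1(C)O[Si](CC)(CC)CC | intermediate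
26 | (13E,15S,21S)-15-hydroxy-21-[(4-methoxybenzyl)oxy] 22(25)-ene, ring hydroxyls as triethylsilyl ethers | C=C[C@H](OCc1ccc(OC)cc1)[C@@H](O)/C=C(\C)CC[C@@H]1[C@@]2(C)CCC[C@@](C)(CO[Si](CC)(CC)CC)[C@@H]2[C@@H](O[Si](CC)(CC)CC)C[C@@]1(C)O[Si](CC)(CC)CC | intermediate
27 | 15-O-triethylsilyl ether of 26 | C=C[C@H](OCc1ccc(OC)cc1)[C@@H](O[Si](CC)(CC)CC)/C=C(\C)CC[C@@H]1[C@@]2(C)CCC[C@@](C)(CO[Si](CC)(CC)CC)[C@@H]2[C@@H](O[Si](CC)(CC)CC)C[C@@]1(C)O[Si](CC)(CC)CC | intermediate
28 | (13E,15S,21R)-21-[(4-methoxybenzyl)oxy]-22-oxo compound (methyl ketone), O6, O8, O15, O18 as triethylsilyl ethers | CC(=O)[C@H](OCc1ccc(OC)cc1)[C@@H](O[Si](CC)(CC)CC)/C=C(\C)CC[C@@H]1[C@@]2(C)CCC[C@@](C)(CO[Si](CC)(CC)CC)[C@@H]2[C@@H](O[Si](CC)(CC)CC)C[C@@]1(C)O[Si](CC)(CC)CC | intermediate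
29 | (13E,15S,21R)-21-hydroxy-22-oxo compound (α-hydroxy ketone), O6, O8, O15, O18 as triethylsilyl ethers | CC(=O)[C@H](O)[C@@H](O[Si](CC)(CC)CC)/C=C(\C)CC[C@@H]1[C@@]2(C)CCC[C@@](C)(CO[Si](CC)(CC)CC)[C@@H]2[C@@H](O[Si](CC)(CC)CC)C[C@@]1(C)O[Si](CC)(CC)CC | intermediate
30 | (triphenylphosphoranylidene)ketene | O=C=C=P(c1ccccc1)(c1ccccc1)c1ccccc1 | starting material
31 | 21-O-[(triphenylphosphoranylidene)acetyl] ester of 29 | CC(=O)[C@H](OC(=O)C=P(c1ccccc1)(c1ccccc1)c1ccccc1)[C@@H](O[Si](CC)(CC)CC)/C=C(\C)CC[C@@H]1[C@@]2(C)CCC[C@@](C)(CO[Si](CC)(CC)CC)[C@@H]2[C@@H](O[Si](CC)(CC)CC)C[C@@]1(C)O[Si](CC)(CC)CC | intermediate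
32 | 6,8,15,18-tetrakis-O-triethylsilyl ether of 33 | CC1=CC(=O)O[C@@H]1[C@@H](O[Si](CC)(CC)CC)/C=C(\C)CC[C@@H]1[C@@]2(C)CCC[C@@](C)(CO[Si](CC)(CC)CC)[C@@H]2[C@@H](O[Si](CC)(CC)CC)C[C@@]1(C)O[Si](CC)(CC)CC | intermediate
33 | target, (13E,15S,21S)-6α,8α,15,18-tetrahydroxy labdane-type butenolide | CC1=CC(=O)O[C@@H]1[C@@H](O)/C=C(\C)CC[C@@H]1[C@@]2(C)CCC[C@@](C)(CO)[C@@H]2[C@@H](O)C[C@@]1(C)O | target

## Step count and least certain steps

Total: 21 steps. Longest linear sequence: 18 steps (steps 1–12 and 16–21); steps 13–15 form the three-step side branch to aldehyde 23.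

Step 7 (key step). What may go wrong: slow C–H cleavage at the neopentyl methyl, so that silane redistribution, loss of the Si–H tether by adventitious hydrolysis or hydrosilylation of norbornene consumes the substrate; partial reaction at another methyl would lower site selectivity. Fallback (sets out from 8, returns at 12): the same 6α-oxygen is used as an alkoxy radical instead of a silicon carrier. A hypoiodite reaction of 8 (PhI(OAc)2, I2, cyclohexane, visible light) should abstract a C18 hydrogen by 1,5-transfer and close the 6α,18-cyclic ether F1. Catalytic RuCl3 with NaIO4 then oxidises the ether methylene to the 18,6α-lactone F2, LiAlH4 opens it to the 8-O-trimethylsilyl 6α,18-diol F3, and Bu4NF removes the silyl group to give 12.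

Step 16. What may go wrong: loss of configuration at C21 of the aldehyde by enolisation or double-bond migration before addition, and incomplete chelation control giving the 15-epimer. Fallback (sets out from 16, returns at 28): the polarity of the union is reversed so that both stereocentres are set by an auxiliary. Alane 17, made from 16 as in step 12, is converted with n-BuLi into its ate complex and trapped with paraformaldehyde to give the (E)-allylic alcohol F4, which MnO2 oxidises to the enal F5. The glycolyl oxazolidinone F6, made by N-acylation of (R)-4-benzyloxazolidin-2-one with (4-methoxybenzyloxy)acetyl chloride, is enolised with Bu2BOTf/Et3N and added to F5 in an Evans syn-aldol reaction to give the adduct F7 with the C15 and C21 arrangement of 33. Me3Al/MeONHMe·HCl gives the Weinreb amide F8, TESOTf its 15-O-triethylsilyl ether F9, and MeMgBr converts F9 into 28. This path also avoids aldehyde 23 and the Wacker step.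

Step 18. What may go wrong: oxypalladation at the terminal carbon under the influence of the allylic ether (aldehyde formation), or slow turnover at a hindered alkene with erosion of the silyl ethers by the Lewis-acidic medium. Fallback (sets out from 27, returns at 28): hydration and oxidation in two steps. Oxymercuration of the monosubstituted alkene (Hg(OAc)2, THF/H2O), which should react faster than the trisubstituted one, and reduction with NaBH4 give the C22 carbinol F10 as a mixture of C22 epimers; Dess–Martin oxidation converts both into 28.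

Step 20. What may go wrong: epimerisation at C21 by enolisation of the acylated hydroxy ketone before ring closure, or slow acylation of the hindered O21. Fallback (sets out from 29, returns at 32): ring closure by an aldol instead of a Wittig reaction. Acylation of O21 with bromoacetyl bromide and pyridine gives the bromoacetate F11; SmI2 in THF at −78 °C effects an intramolecular Reformatsky reaction onto the C22 ketone to give the β-hydroxy lactone F12; dehydration with SOCl2/pyridine gives 32.

Step 5. What may go wrong: non-selective methanolysis, i.e. loss of both silyl groups or incomplete cleavage at the hindered O6. Fallback (sets out from 6, returns at 10): the order is reversed. Iridium-catalysed dehydrogenative silylation of 6 with one equivalent of 9 should take the secondary hydroxyl first and give the 8-hydroxy hydrosilyl ether F13; N-(trimethylsilyl)imidazole, a neutral silyl donor that tolerates the Si–H bond, then caps O8 to give 10.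

## Further compounds

F1 | step 7 | 6α,18-epoxy-13,13-(ethylenedioxy)-8α-(trimethylsilyloxy)-14,15-dinorlabdane | CC1(CC[C@@H]2[C@@]3(C)CCC[C@@](C)(CO4)[C@@H]3[C@@H]4C[C@@]2(C)O[Si](C)(C)C)OCCO1
F2 | step 7 | 13,13-(ethylenedioxy)-8α-(trimethylsilyloxy)-14,15-dinorlabdan-18,6α-olide | CC1(CC[C@@H]2[C@@]3(C)CCC[C@@](C)(C(=O)O4)[C@@H]3[C@@H]4C[C@@]2(C)O[Si](C)(C)C)OCCO1
F3 | step 7 | 13,13-(ethylenedioxy)-8α-(trimethylsilyloxy)-14,15-dinorlabdane-6α,18-diol | CC1(CC[C@@H]2[C@@]3(C)CCC[C@@](C)(CO)[C@@H]3[C@@H](O)C[C@@]2(C)O[Si](C)(C)C)OCCO1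
F4 | step 16 | (13E)-6α,8α,18-tris(triethylsilyloxy)labd-13-en-15-ol | OC/C=C(\C)CC[C@@H]1[C@@]2(C)CCC[C@@](C)(CO[Si](CC)(CC)CC)[C@@H]2[C@@H](O[Si](CC)(CC)CC)C[C@@]1(C)O[Si](CC)(CC)CC
F5 | step 16 | (13E)-6α,8α,18-tris(triethylsilyloxy)labd-13-en-15-al | O=C/C=C(\C)CC[C@@H]1[C@@]2(C)CCC[C@@](C)(CO[Si](CC)(CC)CC)[C@@H]2[C@@H](O[Si](CC)(CC)CC)C[C@@]1(C)O[Si](CC)(CC)CC
F6 | step 16 | (R)-4-benzyl-3-{[(4-methoxybenzyl)oxy]acetyl}oxazolidin-2-one | COc1ccc(COCC(=O)N2[C@H](Cc3ccccc3)COC2=O)cc1
F7 | step 16 | (4R)-4-benzyl-3-[(2R,3S)-3-hydroxy-2-(4-methoxybenzyloxy)acyl]oxazolidin-2-one syn-aldol adduct of F5 | O=C1OC[C@@H](Cc2ccccc2)N1C(=O)[C@H](OCc1ccc(OC)cc1)[C@@H](O)/C=C(\C)CC[C@@H]1[C@@]2(C)CCC[C@@](C)(CO[Si](CC)(CC)CC)[C@@H]2[C@@H](O[Si](CC)(CC)CC)C[C@@]1(C)O[Si](CC)(CC)CC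
F8 | step 16 | N-methoxy-N-methyl amide corresponding to F7 | CON(C)C(=O)[C@H](OCc1ccc(OC)cc1)[C@@H](O)/C=C(\C)CC[C@@H]1[C@@]2(C)CCC[C@@](C)(CO[Si](CC)(CC)CC)[C@@H]2[C@@H](O[Si](CC)(CC)CC)C[C@@]1(C)O[Si](CC)(CC)CC
F9 | step 16 | 15-O-triethylsilyl ether of F8 | CON(C)C(=O)[C@H](OCc1ccc(OC)cc1)[C@@H](O[Si](CC)(CC)CC)/C=C(\C)CC[C@@H]1[C@@]2(C)CCC[C@@](C)(CO[Si](CC)(CC)CC)[C@@H]2[C@@H](O[Si](CC)(CC)CC)C[C@@]1(C)O[Si](CC)(CC)CC
F10 | step 18 | 22-hydroxy compound (C22 epimers) corresponding to 28 | CC(O)[C@H](OCc1ccc(OC)cc1)[C@@H](O[Si](CC)(CC)CC)/C=C(\C)CC[C@@H]1[C@@]2(C)CCC[C@@](C)(CO[Si](CC)(CC)CC)[C@@H]2[C@@H](O[Si](CC)(CC)CC)C[C@@]1(C)O[Si](CC)(CC)CC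
F11 | step 20 | 21-O-bromoacetate of 29 | CC(=O)[C@H](OC(=O)CBr)[C@@H](O[Si](CC)(CC)CC)/C=C(\C)CC[C@@H]1[C@@]2(C)CCC[C@@](C)(CO[Si](CC)(CC)CC)[C@@H]2[C@@H](O[Si](CC)(CC)CC)C[C@@]1(C)O[Si](CC)(CC)CC
F12 | step 20 | 22-hydroxy-22-methyl γ-lactone (C22 epimers), O6, O8, O15, O18 as triethylsilyl ethers | CC1(O)CC(=O)O[C@@H]1[C@@H](O[Si](CC)(CC)CC)/C=C(\C)CC[C@@H]1[C@@]2(C)CCC[C@@](C)(CO[Si](CC)(CC)CC)[C@@H]2[C@@H](O[Si](CC)(CC)CC)C[C@@]1(C)O[Si](CC)(CC)CC
F13 | step 5 | 6α-(diethylsilyloxy)-13,13-(ethylenedioxy)-14,15-dinorlabdan-8α-ol | CC1(CC[C@@H]2[C@@]3(C)CCCC(C)(C)[C@@H]3[C@@H](O[SiH](CC)CC)C[C@@]2(C)O)OCCO1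
A1 | alternative 1 | 3β-hydroxy-18-(tert-butyldiphenylsilyloxy)drim-7-en-11-yl acetate | CC(=O)OC[C@@H]1[C@@]2(C)CC[C@H](O)[C@@](C)(CO[Si](c3ccccc3)(c3ccccc3)C(C)(C)C)[C@@H]2CC=C1C
A2 | alternative 2 | dehydroabietic acid | CC(C)C1=CC2=C(C=C1)[C@]3(CCC[C@@]([C@@H]3CC2)(C)C(=O)O)C
A3 | alternative 2 | 6α,18-diacetoxy 8α,12-lactone of sclareolide type | O=C1C[C@@H]2[C@@]3(C)CCC[C@@](C)(COC(C)=O)[C@@H]3[C@@H](OC(C)=O)C[C@@]2(C)O1
A4 | alternative 3 | 8α-hydroxy-8β-methyl-9-oxo Δ5-octalin, 18-benzyl ether | O=C1[C@@]2(C)CCC[C@@](C)(COCc3ccccc3)C2=CC[C@@]1(C)O
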